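## Structural features

The target 19 (C24H18O12) is a linear tetramer of phloroglucinol units: four benzene rings joined B–O–A–O–C–O–D by three diaryl ether oxygens, with nine free phenolic hydroxyls, no ring other than the arenes and no stereocentre. Ring A is 1,3,5-trioxygenated (one OH, two aryloxy groups). Rings B, C and D are 1,2,3,5-tetraoxygenated: the ether-bearing C1 of each lies between hydroxyls at C2 and C6, and C4 carries OH in rings B and D and the ether oxygen to ring D in ring C. Every ether oxygen is therefore bound to at least one carbon flanked by two oxygenated carbons, which is electron-rich and hindered and the worst case for metal-mediated C–O coupling. The free polyphenol is sensitive to air in base, to electrophiles and to strong oxidants, so the hydroxyls should be revealed late and under neutral conditions. The difficulty is regiochemical, not stereochemical: twelve oxygens on four rings must be placed and differentiated, and three hindered ether bonds must be made without scrambling. The key step exploits the fact that the six hydroxylated carbons C2 and C6 of rings B, C and D all stand ortho to an ether-bearing C1. A formyl group at each of these positions first activates a C1–F bond for phenoxide displacement and is afterwards exchanged for oxygen by peracid-induced aryl migration.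

## Logic of the disconnections

19 ⇒ 18. The three O–CH2 bonds of benzyl ethers on ring A and on C4 of rings B and D are cut. Hydrogenolysis is neutral and leaves only a volatile by-product, so the air-sensitive polyphenol appears in the last flask without base or Lewis acid. The forward step demands exclusion of air and a substrate free of catalyst poisons.

18 ⇒ 16 (through 17). The six aryl C–O bonds at C2 and C6 of rings B, C and D are cut and replaced by C–CHO bonds. This turns three electron-rich, hindered rings into electron-poor ones whose C1 is activated for ether formation, and it reduces the oxygenation problem to one repeated operation. The forward step must achieve aryl migration in preference to hydride migration at all six sites, must not oxidise ring A, and must release the phenols only after the oxidant is gone.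

16 ⇒ 15 + 12. The ether bond between the ring A oxygen and C1 of ring C is cut. This is the most convergent cut, with two rings on each side, and C1 of ring C carries fluoride between two formyl groups in 12. The forward step requires that the phenoxide of 15 displaces fluoride and does not exchange one of the aryloxy groups that sit on equally activated carbons.

15 ⇒ 14 + 10. The ether bond between the second ring A oxygen and C1 of ring B is cut. Both fragments are simple monocyclic compounds. The forward step requires mono-arylation of a symmetric diol.

12 ⇒ 7 + 10 (through 11). The ether bond between the C4 oxygen of ring C and C1 of ring D is cut, and the two ring C formyl groups are traced back to dioxolanes. With the aldehydes masked, the C–F bond of the nucleophile is not activated, so the phenoxide cannot attack a second molecule of its own kind or of the product. This replaces a free hydroxy-fluoro-dialdehyde, which would oligomerise. The forward step requires acetal hydrolysis that leaves the new ether and the benzyl group untouched.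

10 ⇒ 7 + 8 (through 9). The benzyl O–CH2 bond and the two acetals are cut. The same phenol thus serves rings B, C and D. Alkylation is done while C–F is still unactivated, so no diaryl ether can form.

14 ⇒ 13 + 8. One benzyl O–CH2 bond is cut. The forward step is a statistical mono-alkylation of a cheap triol and must favour oxygen over carbon alkylation.

7 ⇒ 4 (through 5 and 6). The phenolic C–O bond is traced to the C–Br bond. The forward step needs an aryl-metal species that tolerates acetals and does not eliminate fluoride, and an oxidation that the acetals survive.

4 ⇒ 3 ⇒ 2 ⇒ 1. The acetal C–O bonds, then the carbonyl oxygens (from CHBr2 groups), then four benzylic C–Br bonds are removed, which leads to a commercial xylene. The forward steps need exhaustive but not excessive benzylic bromination, and a hydrolysis free of nucleophiles that could displace the fluoride once it is activated.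

## Other disconnections considered

Alternative 1: The cut runs through rings B and D themselves, at the C2–C3 and C5–C6 bonds of each. Each terminal ring falls apart into a malonate unit (the future C1 with its two ester carbons as C2 and C6) and a three-carbon oxoglutarate unit (C3, C4, C5). In the forward direction the bis(aryloxymalonate) A2 would be condensed under alkoxide base with two equivalents of dimethyl 3-oxoglutarate A3. Two Claisen-type C-acylations per ring and enolisation would give the tetraester A1, in which rings B and D are phloroglucinol dicarboxylates.
- In its favour: the ether oxygens of rings B and D are attached to an sp3 malonate carbon, not to a hindered arene. All oxygens arrive at the correct oxidation level, so no multi-site oxidation is needed; on this point the alternative is better than the chosen plan. Two rings are built in one two-directional operation.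
- Against it here: a malonate with an aryloxy group on its central carbon is a hindered acyl acceptor, A3 can condense with itself, and the condensation is reversible. After the key step, four esters must be hydrolysed and decarboxylated and three methyl ethers cleaved by a boron trihalide on a nearly finished polyphenol. Ring C and the hindered ether between rings A and C are not addressed.
- Comparison: on structure, it solves two of the three tetraoxygenated rings, whereas the chosen plan treats all three by one device. On mechanism, a base-driven double condensation with several competing enolates stands against six irreversible aryl migrations of a well-known type. On step economy, the ring construction is short, but the decarboxylation and demethylation endgame and the separate synthesis of the core of A2 should make the total at best equal, and the last deprotection is harsher than the hydrogenolysis of 18.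

Alternative 2: Ring C is dissected at C2–C3 and C4–C5. The four-carbon piece is the cyclobutenone A5 (future C1, C2, C5, C6, with the aryloxy group of rings A and B on the future C1 and an ethoxy group on the future C6). The two-carbon piece is the aryl ethynyl ether A6 (future C3 and C4 with the ring D oxygen). Heating A5 with A6 would open the cyclobutenone to a vinylketene, which adds to the ynol ether in a regioselective [2+2] step. A second ring opening, a six-electron electrocyclisation and tautomerisation would give the phenol A4.
- In its favour: the most congested ring is built with both ether oxygens already attached, so neither of its ether bonds has to be formed on a doubly ortho-substituted arene; here the alternative is better than the chosen plan. The cascade is thermal, needs no reagent and involves no change of oxidation state.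
- Against it here: A5 requires an aryloxyketene cycloaddition and A6 is a sensitive ynol ether of a hindered phenol. Ring C emerges needlessly desymmetrised (one OH, one OEt). Eight alkyl ethers must be cleaved at the end by a boron trihalide. The ether between rings A and B still has to be made by a hindered coupling.
- Comparison: on structure, it handles the hardest ring elegantly but leaves rings B and D to classical chemistry. On mechanism, one pericyclic cascade with one regiochemical decision stands against six aryl migrations; neither plan has a stereochemical issue, and both are convergent at the key step, where they are equal. On step economy, the multistep syntheses of A5 and A6 and the eightfold dealkylation should make the route longer than the chosen one.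

Alternative 3: Three C–O bonds are cut, at the hydroxyl-bearing carbon of ring A and at C4 of rings B and D. This leaves the deoxy tetra(aryl ether) A8 with six methyl ethers. In the forward direction an iridium-catalysed C–H borylation with a pinacol-derived diboron reagent, followed by oxidation of the three C–B bonds in the same pot, would give the triphenol A7.
- In its favour: steric control selects the wanted positions. On ring A only the C–H meta to both aryloxy groups is unflanked, on rings B and D only the C–H para to the ether has no ortho substituent, and both C–H bonds of ring C are blocked. A8 should be reachable in a few copper-catalysed etherifications, with no polyaldehyde and no statistical step. In step economy the alternative is clearly better than the chosen plan.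
- Against it here: electron-rich anisole-type rings are slow in C–H borylation and three sites must all react. Borylation next to a methoxy group on rings B and D is a plausible minor pathway and would lead to isomeric phenols. The six methyl ethers of A7, all ortho to diaryl ether oxygens, need a boron trihalide, the harshest end for this polyphenol. The ether couplings for A8 involve doubly ortho-substituted phenols.
- Comparison: on structure, three of the twelve oxygens are introduced late, against six in the chosen plan. On mechanism, both plans rest on a late multi-site carbon-to-oxygen conversion and are equal in concept. The chosen plan has the advantage that the groups to be oxidised also make the ether bonds easy and that the end is a neutral hydrogenolysis.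

Key step: step 10

Remark: ring letters follow B–O–A–O–C–O–D with A the 1,3,5-trioxygenated ring. The hexaaldehyde 16 and the hexaphenol 18 map atom for atom onto 19, so no structural correction is needed. The design change is upstream: ring C enters as the bis-acetal phenol 7, not as a free hydroxy-fluoro-dialdehyde.

## Route

Step 1
Reactants: 1 5-bromo-2-fluoro-1,3-dimethylbenzene
Product: 2 5-bromo-1,3-bis(dibromomethyl)-2-fluorobenzene
Conditions: NBS (4.5 equiv), AIBN (cat.), PhCF3, reflux, hν
Reagents that add atoms: N-bromosuccinimide, O=C1CCC(=O)N1Br
Why: Wohl–Ziegler radical bromination; each methyl group should be taken to the gem-dibromide because a third halogenation of a CHBr2 group is much slower for steric and polar reasons, and the aryl C–F and C–Br bonds are inert to bromine radicals.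

Step 2
Reactants: 2 5-bromo-1,3-bis(dibromomethyl)-2-fluorobenzene
Product: 3 5-bromo-2-fluoroisophthalaldehyde
Conditions: AgNO3 (4.4 equiv), acetone/H2O, 50 °C, dark
Reagents that add atoms: water, O
Why: Silver-assisted hydrolysis of benzal bromides (SN1 type): the silver cation abstracts bromide, water traps the α-bromobenzyl cation and the bromohydrin collapses to the aldehyde; the medium stays acidic, so nothing present can displace the newly activated fluoride.

Step 3
Reactants: 3 5-bromo-2-fluoroisophthalaldehyde
Product: 4 2,2'-(5-bromo-2-fluoro-1,3-phenylene)bis(1,3-dioxolane)
Conditions: HOCH2CH2OH, p-TsOH·H2O (cat.), toluene, reflux, Dean–Stark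
Reagents that add atoms: ethylene glycol, OCCO
Why: Acid-catalysed acetalisation with azeotropic removal of water; the dioxolanes protect the carbonyl groups from the organolithium of step 4 and switch off the activation of the C–F bond.

Step 4
Reactants: 4 2,2'-(5-bromo-2-fluoro-1,3-phenylene)bis(1,3-dioxolane)
Product: 7 4-fluoro-3,5-di(1,3-dioxolan-2-yl)phenol, via aryllithium 5 (not isolated), via lithium aryltrimethoxyborate 6 (not isolated)
Conditions: n-BuLi, THF, −78 °C; B(OMe)3, −78 → 0 °C; H2O2, aq. NaOH, 0 °C → rt; neutral work-up
Reagents that add atoms: hydrogen peroxide, OO (phenol oxygen); n-butyllithium, [Li]CCCC, and trimethyl borate, COB(OC)OC, leave atoms only in 5 and 6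
Why: Bromine–lithium exchange is faster at −78 °C than any deprotonation and the lithium sits para to fluorine, so no aryne can form; borate trapping and alkaline peroxide then effect the 1,2-aryl shift from boron to oxygen (borylation–oxidation), and the acetals are stable to base.

Step 5
Reactants: 7 4-fluoro-3,5-di(1,3-dioxolan-2-yl)phenol; 8 benzyl bromide
Product: 10 5-(benzyloxy)-2-fluoroisophthalaldehyde, via benzyl ether bis(dioxolane) 9 (not isolated)
Conditions: K2CO3, DMF, rt; then 2 M aq. HCl, THF, rt
Reagents that add atoms: water, O (carbonyl oxygens after acetal hydrolysis)
Why: Williamson ether synthesis on a phenoxide whose C–F bond lies between acetals and is not activated, so no diaryl ether can form; dilute acid then hydrolyses both dioxolanes (acetal hydrolysis) while the benzyl ether and C–F bond are stable.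

Step 6
Reactants: 7 4-fluoro-3,5-di(1,3-dioxolan-2-yl)phenol; 10 5-(benzyloxy)-2-fluoroisophthalaldehyde
Product: 12 5-[4-(benzyloxy)-2,6-diformylphenoxy]-2-fluoroisophthalaldehyde, via diaryl ether bis(dioxolane) 11 (not isolated)
Conditions: Cs2CO3, MeCN, rt → 50 °C; then 2 M aq. HCl, THF, rt
Reagents that add atoms: water, O (carbonyl oxygens after acetal hydrolysis)
Why: Nucleophilic aromatic substitution by addition–elimination through a Meisenheimer adduct stabilised by both ortho formyl groups of 10; the nucleophile 7 cannot serve as an electrophile because its own C–F bond lies between acetals, which excludes oligomerisation, and the acid hydrolysis then unmasks the ring C aldehydes and with them the activation of the second C–F bond.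

Step 7
Reactants: 13 phloroglucinol; 8 benzyl bromide
Product: 14 5-(benzyloxy)benzene-1,3-diol
Conditions: 13 (3 equiv), K2CO3, DMF, 0 °C → rt, slow addition of 8
Reagents that add atoms: none
Why: Williamson O-alkylation; the excess of the cheap triol and the slow addition bias the statistics toward the mono-ether, carbonate in a dipolar aprotic solvent favours oxygen over carbon alkylation, and the water-soluble triol is washed out.

Step 8
Reactants: 14 5-(benzyloxy)benzene-1,3-diol; 10 5-(benzyloxy)-2-fluoroisophthalaldehyde
Product: 15 5-(benzyloxy)-2-[3-(benzyloxy)-5-hydroxyphenoxy]isophthalaldehyde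
Conditions: 14 (3 equiv), Cs2CO3, MeCN, rt, slow addition of 10
Reagents that add atoms: none
Why: Nucleophilic aromatic substitution as in step 6; the diol is in excess so that mono-arylation should dominate, the first electron-poor aryloxy group lowers the nucleophilicity of the remaining phenoxide, and surplus 14 is recovered.

Step 9
Reactants: 15 5-(benzyloxy)-2-[3-(benzyloxy)-5-hydroxyphenoxy]isophthalaldehyde; 12 5-[4-(benzyloxy)-2,6-diformylphenoxy]-2-fluoroisophthalaldehyde
Product: 16 5-(benzyloxy)-2-[3-(benzyloxy)-5-{4-[4-(benzyloxy)-2,6-diformylphenoxy]-2,6-diformylphenoxy}phenoxy]isophthalaldehyde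
Conditions: Cs2CO3 (1.2 equiv), MeCN, rt
Reagents that add atoms: none
Why: Nucleophilic aromatic substitution with one equivalent of each partner; fluoride is a far better nucleofuge than aryloxide in addition–elimination and ring C of 12 (para aryloxy) is more electrophilic than the benzyloxy-bearing ring D, so the phenoxide should enter at C–F and not exchange an aryloxy group, and mild base at room temperature protects the three doubly activated ether carbons of the product.

Step 10
Reactants: 16 5-(benzyloxy)-2-[3-(benzyloxy)-5-{4-[4-(benzyloxy)-2,6-diformylphenoxy]-2,6-diformylphenoxy}phenoxy]isophthalaldehyde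
Product: 18 5-(benzyloxy)-2-[3-(benzyloxy)-5-{4-[4-(benzyloxy)-2,6-dihydroxyphenoxy]-2,6-dihydroxyphenoxy}phenoxy]benzene-1,3-diol, via hexaformate 17 (not isolated)
Conditions: mCPBA (9 equiv), CH2Cl2, 0 → 40 °C; Me2S; then HCl/MeOH (degassed), 0 °C → rt, Ar
Reagents that add atoms: 3-chloroperbenzoic acid, OOC(=O)c1cccc(Cl)c1
Why: The peracid adds to each formyl group to give a Criegee adduct, from which the aryl carbon migrates to the proximal peroxide oxygen as 3-chlorobenzoate departs, giving an aryl formate (Baeyer–Villiger oxidation of an aryl aldehyde, Dakin type); acidic methanolysis then transesterifies the six formates of 17. The closest known reaction is the peracid oxidation of ortho-alkoxy- and ortho-aryloxybenzaldehydes to phenols, routinely paired with fluoride displacement on ortho-fluorobenzaldehydes in diaryl ether synthesis; running it six times on one molecule applies the same reaction. No ring is closed and no stereocentre is formed. The selectivity required is aryl over hydride migration at every site, and it is secured because each migrating carbon (C2 or C6 of rings B, C and D) is ortho to the ether oxygen on C1, whose lone pair stabilises the electron-poor migrating terminus. The first oxidation on a ring is the slow one because the second formyl group withdraws electrons; once that group has become a formyloxy group the ring is more electron-rich and the second migration should be faster, so partly oxidised species funnel to 17. Arene hydroxylation is avoided because the phenols stay masked as formates until the peracid has been destroyed and because ring A carries two weakly donating aryloxy groups. Benzyl and diaryl ethers are inert to peracid and to methanolic HCl, and acidic cleavage of the formates keeps 18 away from base and air.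

Step 11
Reactants: 18 5-(benzyloxy)-2-[3-(benzyloxy)-5-{4-[4-(benzyloxy)-2,6-dihydroxyphenoxy]-2,6-dihydroxyphenoxy}phenoxy]benzene-1,3-diol
Product: 19 2-[3-{4-(2,4,6-trihydroxyphenoxy)-2,6-dihydroxyphenoxy}-5-hydroxyphenoxy]benzene-1,3,5-triol (CNP0159471.0)
Conditions: H2 (1 atm), 10% Pd/C, EtOAc/MeOH (degassed), rt; filtration under Ar
Reagents that add atoms: none
Why: Hydrogenolysis of three benzylic C–O bonds over palladium under neutral conditions, with toluene as the only by-product; diaryl ethers and arenes are not reduced at one atmosphere and room temperature, and air is excluded because the polyphenol is oxidisable.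

## Compound list

1 | 5-bromo-2-fluoro-1,3-dimethylbenzene | Cc1cc(Br)cc(C)c1F | starting material
2 | 5-bromo-1,3-bis(dibromomethyl)-2-fluorobenzene | BrC(Br)c1cc(Br)cc(C(Br)Br)c1F | intermediate
3 | 5-bromo-2-fluoroisophthalaldehyde | O=Cc1cc(Br)cc(C=O)c1F | intermediate
4 | 2,2'-(5-bromo-2-fluoro-1,3-phenylene)bis(1,3-dioxolane) | Brc1cc(C2OCCO2)c(F)c(C2OCCO2)c1 | intermediate
5 | [4-fluoro-3,5-di(1,3-dioxolan-2-yl)phenyl]lithium (not isolated) | [Li]c1cc(C2OCCO2)c(F)c(C2OCCO2)c1 | intermediate
6 | lithium [4-fluoro-3,5-di(1,3-dioxolan-2-yl)phenyl]trimethoxyborate (not isolated) | [Li+].CO[B-](OC)(OC)c1cc(C2OCCO2)c(F)c(C2OCCO2)c1 | intermediate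
7 | 4-fluoro-3,5-di(1,3-dioxolan-2-yl)phenol | Oc1cc(C2OCCO2)c(F)c(C2OCCO2)c1 | intermediate
8 | benzyl bromide | BrCc1ccccc1 | starting material
9 | 2,2'-[5-(benzyloxy)-2-fluoro-1,3-phenylene]bis(1,3-dioxolane) (not isolated) | c1ccccc1COc1cc(C2OCCO2)c(F)c(C2OCCO2)c1 | intermediate
10 | 5-(benzyloxy)-2-fluoroisophthalaldehyde | O=Cc1cc(OCc2ccccc2)cc(C=O)c1F | intermediate
11 | 5-(benzyloxy)-2-[4-fluoro-3,5-di(1,3-dioxolan-2-yl)phenoxy]isophthalaldehyde (not isolated) | O=Cc1cc(OCc2ccccc2)cc(C=O)c1Oc1cc(C2OCCO2)c(F)c(C2OCCO2)c1 | intermediate
12 | 5-[4-(benzyloxy)-2,6-diformylphenoxy]-2-fluoroisophthalaldehyde | O=Cc1cc(OCc2ccccc2)cc(C=O)c1Oc1cc(C=O)c(F)c(C=O)c1 | intermediate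
13 | phloroglucinol (benzene-1,3,5-triol) | Oc1cc(O)cc(O)c1 | starting material
14 | 5-(benzyloxy)benzene-1,3-diol | Oc1cc(O)cc(OCc2ccccc2)c1 | intermediate
15 | 5-(benzyloxy)-2-[3-(benzyloxy)-5-hydroxyphenoxy]isophthalaldehyde | O=Cc1cc(OCc2ccccc2)cc(C=O)c1Oc1cc(O)cc(OCc2ccccc2)c1 | intermediate
16 | 5-(benzyloxy)-2-[3-(benzyloxy)-5-{4-[4-(benzyloxy)-2,6-diformylphenoxy]-2,6-diformylphenoxy}phenoxy]isophthalaldehyde (hexaaldehyde, precursor of the key step) | O=Cc1cc(OCc2ccccc2)cc(C=O)c1Oc1cc(OCc2ccccc2)cc(Oc2c(C=O)cc(Oc3c(C=O)cc(OCc4ccccc4)cc3C=O)cc2C=O)c1 | intermediate
17 | hexakis(formate) of 18, each CHO of 16 replaced by OCHO (not isolated) | O=COc1cc(OCc2ccccc2)cc(OC=O)c1Oc1cc(OCc2ccccc2)cc(Oc2c(OC=O)cc(Oc3c(OC=O)cc(OCc4ccccc4)cc3OC=O)cc2OC=O)c1 | intermediate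
18 | 5-(benzyloxy)-2-[3-(benzyloxy)-5-{4-[4-(benzyloxy)-2,6-dihydroxyphenoxy]-2,6-dihydroxyphenoxy}phenoxy]benzene-1,3-diol (tri-O-benzyl target, product of the key step) | Oc1cc(OCc2ccccc2)cc(O)c1Oc1cc(OCc2ccccc2)cc(Oc2c(O)cc(Oc3c(O)cc(OCc4ccccc4)cc3O)cc2O)c1 | intermediate
19 | 2-[3-{4-(2,4,6-trihydroxyphenoxy)-2,6-dihydroxyphenoxy}-5-hydroxyphenoxy]benzene-1,3,5-triol (CNP0159471.0) | Oc1cc(Oc2c(O)cc(O)cc2O)cc(Oc2c(O)cc(Oc3c(O)cc(O)cc3O)cc2O)c1 | target

## Step count and risk assessment

Total step count: 11. Longest linear sequence: 9 steps (steps 1, 2, 3, 4, 5, 6, 9, 10, 11, from 1 to 19). Steps 7 and 8 form the short second branch.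

Least certain steps:

Step 10 (key step). Hydride migration may compete with aryl migration at the first oxidation of each ring, while a second electron-withdrawing formyl group is still present; this would lead to carboxylic acids. Uneven conversion over six sites and hydroxylation of ring A by excess peracid are further risks. Fallback: set out from 16 and take away the hydride option. Sixfold addition of MeMgBr (THF, −78 °C) should give the hexakis(1-hydroxyethyl) compound F1 as a diastereomer mixture of no consequence. Oxidation with IBX (DMSO/EtOAc) should give the hexaacetyl compound F2. Baeyer–Villiger oxidation of the six aryl methyl ketones with mCPBA, where only aryl or methyl can migrate and aryl is strongly preferred, should give the hexaacetate F3. Methanolysis with HCl/MeOH under argon rejoins the route at 18.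

Step 9. The phenoxide of 15 may attack a doubly formyl-activated, aryloxy-bearing carbon (C1 of ring D in 12, or C1 of rings B and C in the product) and scramble the ethers. It may also add through carbon to an aldehyde. Fallback: a linear order in which the last electrophile carries no exchangeable aryloxy group. From 7, allylation (allyl bromide, K2CO3, DMF) should give the allyl ether bis(dioxolane) F4, and acid hydrolysis the 5-(allyloxy)-2-fluoroisophthalaldehyde F5. Fluoride displacement on F5 by 15 (Cs2CO3, MeCN) should give the ring B–A–C tetraaldehyde allyl ether F6. Deallylation with Pd(PPh3)4 (zerovalent palladium) and sodium p-toluenesulfinate in THF should give the ring C phenol F7. Its weakly nucleophilic phenoxide then displaces fluoride from 10 and rejoins the route at 16.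

Step 8. Double arylation of the diol and wasteful consumption of 10 are likely if the statistical bias is insufficient, and the electron-rich ring of 14 may attack an aldehyde through carbon. Fallback: differentiate the two hydroxyls before the arylation. From 14, mono-allylation (allyl bromide, K2CO3, acetone) at the stage of cheap materials should give 3-(allyloxy)-5-(benzyloxy)phenol F8. Its single phenoxide displaces fluoride from 10 to give 2-[3-(allyloxy)-5-(benzyloxy)phenoxy]-5-(benzyloxy)isophthalaldehyde F9. Deallylation with Pd(PPh3)4 and sodium p-toluenesulfinate rejoins the route at 15.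

Step 7. Carbon benzylation and over-benzylation of the ambident phloroglucinol anion may erode the mono-ether. Fallback: a non-statistical route from commercial 3,5-dibromophenol F10. Benzylation with 8 (K2CO3, DMF) should give 1-(benzyloxy)-3,5-dibromobenzene F11. Double Miyaura borylation (B2pin2, PdCl2(dppf), KOAc, dioxane, 90 °C) should give the bis(pinacol boronate) F12. Oxidation (H2O2, aq. NaOH, THF, 0 °C) rejoins the route at 14.

Step 1. Uneven bromination is likely, because the fourth benzylic bromination is slow and mixtures of tri-, tetra- and pentabromides would be hard to separate. Fallback: from 1, stop at one bromine per methyl group (NBS, 2.1 equiv, AIBN, PhCF3, reflux) to give 5-bromo-1,3-bis(bromomethyl)-2-fluorobenzene F13. Oxidise both benzylic bromides with N-methylmorpholine N-oxide (MeCN, 4 Å molecular sieves, rt); this reagent cannot displace the activated fluoride, and the fallback rejoins the route at 3.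

## Further compounds

F1 | step 10 | hexakis(1-hydroxyethyl) analogue of 16, each CHO replaced by CH(OH)CH3 (diastereomer mixture) | CC(O)c1cc(OCc2ccccc2)cc(C(C)O)c1Oc1cc(OCc2ccccc2)cc(Oc2c(C(C)O)cc(Oc3c(C(C)O)cc(OCc4ccccc4)cc3C(C)O)cc2C(C)O)c1
F2 | step 10 | hexaacetyl analogue of 16, each CHO replaced by COCH3 | CC(=O)c1cc(OCc2ccccc2)cc(C(C)=O)c1Oc1cc(OCc2ccccc2)cc(Oc2c(C(C)=O)cc(Oc3c(C(C)=O)cc(OCc4ccccc4)cc3C(C)=O)cc2C(C)=O)c1
F3 | step 10 | hexaacetate of 18 | CC(=O)Oc1cc(OCc2ccccc2)cc(OC(C)=O)c1Oc1cc(OCc2ccccc2)cc(Oc2c(OC(C)=O)cc(Oc3c(OC(C)=O)cc(OCc4ccccc4)cc3OC(C)=O)cc2OC(C)=O)c1
F4 | step 9 | 2,2'-[5-(allyloxy)-2-fluoro-1,3-phenylene]bis(1,3-dioxolane) | C=CCOc1cc(C2OCCO2)c(F)c(C2OCCO2)c1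
F5 | step 9 | 5-(allyloxy)-2-fluoroisophthalaldehyde | C=CCOc1cc(C=O)c(F)c(C=O)c1
F6 | step 9 | 5-(allyloxy)-2-{3-(benzyloxy)-5-[4-(benzyloxy)-2,6-diformylphenoxy]phenoxy}isophthalaldehyde | O=Cc1cc(OCc2ccccc2)cc(C=O)c1Oc1cc(OCc2ccccc2)cc(Oc2c(C=O)cc(OCC=C)cc2C=O)c1
F7 | step 9 | 2-{3-(benzyloxy)-5-[4-(benzyloxy)-2,6-diformylphenoxy]phenoxy}-5-hydroxyisophthalaldehyde | O=Cc1cc(OCc2ccccc2)cc(C=O)c1Oc1cc(OCc2ccccc2)cc(Oc2c(C=O)cc(O)cc2C=O)c1
F8 | step 8 | 3-(allyloxy)-5-(benzyloxy)phenol | C=CCOc1cc(O)cc(OCc2ccccc2)c1
F9 | step 8 | 2-[3-(allyloxy)-5-(benzyloxy)phenoxy]-5-(benzyloxy)isophthalaldehyde | O=Cc1cc(OCc2ccccc2)cc(C=O)c1Oc1cc(OCC=C)cc(OCc2ccccc2)c1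
F10 | step 7 | 3,5-dibromophenol | Oc1cc(Br)cc(Br)c1
F11 | step 7 | 1-(benzyloxy)-3,5-dibromobenzene | Brc1cc(Br)cc(OCc2ccccc2)c1
F12 | step 7 | 2,2'-[5-(benzyloxy)-1,3-phenylene]bis(4,4,5,5-tetramethyl-1,3,2-dioxaborolane) | CC1(C)OB(OC1(C)C)c1cc(OCc2ccccc2)cc(c1)B1OC(C)(C)C(C)(C)O1
F13 | step 1 | 5-bromo-1,3-bis(bromomethyl)-2-fluorobenzene | BrCc1cc(Br)cc(CBr)c1F
A1 | alternative 1 | tetraester of the tri-O-methyl target with rings B and D formed as 3,5-dicarboxylates | COC(=O)c1c(O)c(C(=O)OC)c(O)c(Oc2cc(OC)cc(Oc3c(OC)cc(Oc4c(O)c(C(=O)OC)c(O)c(C(=O)OC)c4O)cc3OC)c2)c1O
A2 | alternative 1 | bis(aryloxymalonate): tetramethyl ester with one malonate oxygen-linked to ring A and one to C4 of ring C | COC(=O)C(Oc1cc(OC)cc(Oc2c(OC)cc(OC(C(=O)OC)C(=O)OC)cc2OC)c1)C(=O)OC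
A3 | alternative 1 | dimethyl 3-oxoglutarate | COC(=O)CC(=O)CC(=O)OC
A4 | alternative 2 | ring C phenol with C6 ethyl ether and seven methyl ethers | CCOc1cc(Oc2c(OC)cc(OC)cc2OC)cc(O)c1Oc1cc(OC)cc(Oc2c(OC)cc(OC)cc2OC)c1
A5 | alternative 2 | 3-ethoxy-4-[3-methoxy-5-(2,4,6-trimethoxyphenoxy)phenoxy]cyclobut-2-en-1-one | CCOC1=CC(=O)C1Oc1cc(OC)cc(Oc2c(OC)cc(OC)cc2OC)c1
A6 | alternative 2 | 2-(ethynyloxy)-1,3,5-trimethoxybenzene | C#COc1c(OC)cc(OC)cc1OC
A7 | alternative 3 | hexa-O-methyl target (triphenol) | COc1cc(O)cc(OC)c1Oc1cc(O)cc(Oc2c(OC)cc(Oc3c(OC)cc(O)cc3OC)cc2OC)c1
A8 | alternative 3 | deoxy tetra(aryl ether) with six methyl ethers | COc1cccc(OC)c1Oc1cccc(Oc2c(OC)cc(Oc3c(OC)cccc3OC)cc2OC)c1
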